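**Retrosynthetic overview**

- Ring labels: A and F are the terminal 2,4,6-trihydroxyphenyl rings. B and D are the rings bonded to them (C1 biaryl carbon, OH on C2, C4 and C6, ether carbon C5). C is the central 1,2,3-tris(aryloxy) ring and E is the 3,4,5-trihydroxyphenoxy ring.
- Feature used: both carbons of each biaryl bond (ring A to ring B C1, ring F to ring D C1) stand next to a C-OH, and the ring B C6 hydroxyl has the ether carbon C5 on its other side. An O-Si-O bridge from that C6 oxygen to an ortho oxygen of ring A therefore leaves ring B C1-H as the only ortho C-H within reach.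
- Late disconnections: twelve O-CH3 bonds (BBr3) and two silylene bridges (Bu4NF). Before that, both biaryl bonds are cut at once (twofold tethered C-H arylation of a dibromide), then four Si-O bonds, back to the B-C(-E)-D core diol and 2-bromo-3,5-dimethoxyphenol.
- Core: the C-E ether comes from an Ullmann coupling, and the C-B and C-D ethers from a twofold SNAr on 2,6-difluoro-4-methoxybenzaldehyde. Each formyl group ends as a phenol oxygen by Baeyer-Villiger oxidation.
- Ring order: all six benzene rings are bought. The only rings formed are the two seven-membered dioxasilepines, closed together in step 9 and opened again in step 10.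

Key step: step 9

Assumption: the four aromatic starting materials are taken to be catalogue compounds.

Assumption: the two biaryl axes are stereogenic while the ortho groups on the terminal rings differ, that is, in the bridged product of the key step and in the tetraol made from it. These two compounds are expected as atropisomer mixtures and are carried on unseparated. After demethylation rings A and F carry two equal ortho hydroxyls, so the target has no stereogenic element.

**Step 1**
Reactants: 1 2-hydroxy-4,6-dimethoxybenzaldehyde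
Product: 2 2-(benzyloxy)-4,6-dimethoxybenzaldehyde
Conditions: BnBr (1.2 equiv), K2CO3 (1.5 equiv), DMF, 60 °C
Reagents that add atoms: benzyl bromide BrCc1ccccc1
Why: Williamson ether synthesis at the only acidic site, with benzyl chosen because hydrogenolysis will later free this one oxygen per ring (the future silicon anchor of rings B and D) without touching a methyl ether.

**Step 2**
Reactants: 2 2-(benzyloxy)-4,6-dimethoxybenzaldehyde
Product: 4 2-(benzyloxy)-4,6-dimethoxyphenol, via aryl formate 3 (not isolated)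
Conditions: mCPBA (1.3 equiv), CH2Cl2, 0 °C to rt; reductive aqueous wash; then K2CO3 (cat.), MeOH, rt, Ar
Reagents that add atoms: mCPBA (3-chloroperoxybenzoic acid) OOC(=O)c1cccc(Cl)c1
Why: Baeyer-Villiger oxidation of an aryl aldehyde, in which two ortho and one para alkoxy donors make aryl migration much faster than hydride migration, and the formate is then cleaved by base-catalysed transesterification with methanol.

**Step 3**
Reactants: 4 2-(benzyloxy)-4,6-dimethoxyphenol (2.2 equiv), 5 2,6-difluoro-4-methoxybenzaldehyde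
Product: 6 2,6-bis[2-(benzyloxy)-4,6-dimethoxyphenoxy]-4-methoxybenzaldehyde
Conditions: Cs2CO3 (3 equiv), DMSO, 100 °C, Ar
Reagents that add atoms: none
Why: Twofold nucleophilic aromatic substitution by addition-elimination, in which each fluorine is ortho to the formyl acceptor and meta to the methoxy group so that no donor opposes the Meisenheimer charge, and the first aryloxy group also lies meta to the remaining fluorine and does not shut down the second substitution.

**Step 4**
Reactants: 6 2,6-bis[2-(benzyloxy)-4,6-dimethoxyphenoxy]-4-methoxybenzaldehyde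
Product: 8 2,6-bis[2-(benzyloxy)-4,6-dimethoxyphenoxy]-4-methoxyphenol, via ring C formate 7 (not isolated)
Conditions: mCPBA (1.3 equiv), CH2Cl2, 0 °C to rt; reductive aqueous wash; then K2CO3 (cat.), MeOH, rt, Ar
Reagents that add atoms: mCPBA (3-chloroperoxybenzoic acid) OOC(=O)c1cccc(Cl)c1
Why: Baeyer-Villiger oxidation followed by formate methanolysis, favoured because the migrating ring C carbon has a para methoxy and two ortho aryloxy donors, while benzyl and methyl ethers are inert to the peracid and excess oxidant is destroyed before the oxidation-prone phenol is released.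

**Step 5**
Reactants: 8 2,6-bis[2-(benzyloxy)-4,6-dimethoxyphenoxy]-4-methoxyphenol, 9 5-iodo-1,2,3-trimethoxybenzene (1.5 equiv)
Product: 10 1,3-bis[2-(benzyloxy)-4,6-dimethoxyphenoxy]-5-methoxy-2-(3,4,5-trimethoxyphenoxy)benzene
Conditions: CuI (20 mol %), picolinic acid (40 mol %), K3PO4 (2 equiv), DMSO, 100 °C, Ar
Reagents that add atoms: none
Why: Ullmann-type copper-catalysed diaryl ether synthesis, using the picolinate ligand system known to accept phenols with two ortho substituents and an iodide that has no ortho substituent.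

**Step 6**
Reactants: 10 1,3-bis[2-(benzyloxy)-4,6-dimethoxyphenoxy]-5-methoxy-2-(3,4,5-trimethoxyphenoxy)benzene
Product: 11 2,2'-{[5-methoxy-2-(3,4,5-trimethoxyphenoxy)-1,3-phenylene]bis(oxy)}bis(3,5-dimethoxyphenol) (core diol, rings B, C, D, E)
Conditions: H2 (1 atm), 10% Pd/C, EtOAc-MeOH, rt
Reagents that add atoms: none
Why: Catalytic hydrogenolysis cleaves only the two benzylic C-O bonds, because diaryl ethers and aryl methyl ethers are inert to H2 over Pd/C at room temperature.

**Step 7**
Reactants: 12 3,5-dimethoxyphenol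
Product: 13 2-bromo-3,5-dimethoxyphenol
Conditions: NBS (1.0 equiv), iPr2NH (10 mol %), CH2Cl2, -78 to 0 °C
Reagents that add atoms: N-bromosuccinimide O=C1CCC(=O)N1Br
Why: Electrophilic aromatic bromination under secondary-amine catalysis (the known ortho-selective NBS bromination of phenols) should place bromine at C2, next to the hydroxyl and para to a methoxy group, rather than at the more crowded C4, with one equivalent at low temperature limiting dibromination and chromatography removing any C4 isomer.

**Step 8**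
Reactants: 13 2-bromo-3,5-dimethoxyphenol (2.2 equiv), 11 core diol
Product: 15 1,3-bis{2-[(2-bromo-3,5-dimethoxyphenoxy)di-tert-butylsilyloxy]-4,6-dimethoxyphenoxy}-5-methoxy-2-(3,4,5-trimethoxyphenoxy)benzene, via aryloxysilyl triflate 14 (not isolated)
Conditions: 13 added slowly to tBu2Si(OTf)2 (2.2 equiv), 2,6-lutidine (2.5 equiv), CH2Cl2, -78 to 0 °C; then 11 (1 equiv), 2,6-lutidine (3 equiv), DMAP (cat.), 0 to 40 °C
Reagents that add atoms: di-tert-butylsilyl bis(trifluoromethanesulfonate) CC(C)(C)[Si](OS(=O)(=O)C(F)(F)F)(OS(=O)(=O)C(F)(F)F)C(C)(C)C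
Why: Stepwise silyl ether formation with a bifunctional silyl triflate works because the tert-butyl groups make the second triflate displacement much slower than the first, so the bromophenol can be held on silicon as a monotriflate before the diol is added, an order that also prevents one silicon atom from bridging the ring B and ring D hydroxyls of 11.

**Step 9**
Reactants: 15 bis(silylene)-tethered dibromide
Product: 16 1,3-bis[(6,6-di-tert-butyl-1,3,9,11-tetramethoxydibenzo[d,f][1,3,2]dioxasilepin-4-yl)oxy]-5-methoxy-2-(3,4,5-trimethoxyphenoxy)benzene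
Conditions: Pd(OAc)2 (20 mol %), PCy3·HBF4 (40 mol %), PivOH (60 mol %), Cs2CO3 (4 equiv), dry degassed mesitylene (0.01 M), 135 °C, Ar
Reagents that add atoms: none
Why: Zerovalent palladium formed in situ from Pd(OAc)2 and PCy3 inserts into each ring A (ring F) C-Br bond, bromide is exchanged for pivalate, the bound pivalate removes the ring B (ring D) C1 proton by concerted metalation-deprotonation while Cs2CO3 regenerates it, and C-C reductive elimination gives the biaryl. The closest known reaction type is the palladium-catalysed intramolecular direct arylation of unsymmetrical di-tert-butylbis(aryloxy)silanes carrying an ortho bromide, which gives 2,2'-biphenols after desilylation, and here it runs at two identical and independent sites of one molecule. Each seven-membered dibenzodioxasilepine ring closes by aryl-aryl reductive elimination from an eight-membered diarylpalladium ring (Pd, two ring A carbons, O, Si, O, two ring B carbons), with the bulky tert-butyl groups pressing the two aryloxy arms toward each other. No stereocentre is created, and the two new axes are stereogenic only while their ortho groups differ, so the atropisomers are not separated. The step needs site selectivity on rings B and D and chemoselectivity against the C-H bonds of rings C and E: one neighbour of the silylated carbon carries the ether to ring C, so C1-H is the only ortho C-H, and any other aryl C-H would require a ring of ten or more members. Methyl rather than benzyl ethers flank the bromide so that no six-membered benzochromene closure can compete.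

**Step 10**
Reactants: 16 bis(dibenzodioxasilepine)
Product: 17 3,3'-{[5-methoxy-2-(3,4,5-trimethoxyphenoxy)-1,3-phenylene]bis(oxy)}bis(4,4',6,6'-tetramethoxybiphenyl-2,2'-diol)
Conditions: Bu4NF (5 equiv), AcOH (5 equiv), THF, 0 °C to rt, Ar
Reagents that add atoms: none
Why: Fluoride-induced cleavage of aryl silyl ethers is driven by Si-F bond formation, with acetic acid protonating the four phenoxides as they form so that the electron-rich biphenols are not exposed to base, while methyl and diaryl ethers are inert.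

**Step 11**
Reactants: 17 tetraol dodecamethyl ether
Product: 18 CNP0279880.0, 3,3'-{[5-hydroxy-2-(3,4,5-trihydroxyphenoxy)-1,3-phenylene]bis(oxy)}bis(biphenyl-2,2',4,4',6,6'-hexol)
Conditions: BBr3 (30 equiv), CH2Cl2, -78 °C to rt; then ice-water, Ar
Reagents that add atoms: none
Why: In this Lewis-acid cleavage of aryl methyl ethers, boron binds each methoxy oxygen and bromide attacks the methyl carbon, whereas the diaryl ether and biaryl bonds offer no sp3 carbon and persist, and hydrolysis of the aryl borates frees all sixteen hydroxyls.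

**Compound list**
1 | 2-hydroxy-4,6-dimethoxybenzaldehyde | COc1cc(O)c(C=O)c(OC)c1 | starting material
2 | 2-(benzyloxy)-4,6-dimethoxybenzaldehyde | COc1cc(OCc2ccccc2)c(C=O)c(OC)c1 | intermediate
3 | 2-(benzyloxy)-4,6-dimethoxyphenyl formate | COc1cc(OCc2ccccc2)c(OC=O)c(OC)c1 | intermediate
4 | 2-(benzyloxy)-4,6-dimethoxyphenol | COc1cc(OCc2ccccc2)c(O)c(OC)c1 | intermediate
5 | 2,6-difluoro-4-methoxybenzaldehyde | COc1cc(F)c(C=O)c(F)c1 | starting material
6 | 2,6-bis[2-(benzyloxy)-4,6-dimethoxyphenoxy]-4-methoxybenzaldehyde | COc1cc(Oc2c(OC)cc(OC)cc2OCc2ccccc2)c(C=O)c(Oc2c(OC)cc(OC)cc2OCc2ccccc2)c1 | intermediate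
7 | 2,6-bis[2-(benzyloxy)-4,6-dimethoxyphenoxy]-4-methoxyphenyl formate | COc1cc(Oc2c(OC)cc(OC)cc2OCc2ccccc2)c(OC=O)c(Oc2c(OC)cc(OC)cc2OCc2ccccc2)c1 | intermediate
8 | 2,6-bis[2-(benzyloxy)-4,6-dimethoxyphenoxy]-4-methoxyphenol | COc1cc(Oc2c(OC)cc(OC)cc2OCc2ccccc2)c(O)c(Oc2c(OC)cc(OC)cc2OCc2ccccc2)c1 | intermediate
9 | 5-iodo-1,2,3-trimethoxybenzene | COc1cc(I)cc(OC)c1OC | starting material
10 | 1,3-bis[2-(benzyloxy)-4,6-dimethoxyphenoxy]-5-methoxy-2-(3,4,5-trimethoxyphenoxy)benzene | COc1cc(Oc2c(OC)cc(OC)cc2OCc2ccccc2)c(Oc2cc(OC)c(OC)c(OC)c2)c(Oc2c(OC)cc(OC)cc2OCc2ccccc2)c1 | intermediate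
11 | 2,2'-{[5-methoxy-2-(3,4,5-trimethoxyphenoxy)-1,3-phenylene]bis(oxy)}bis(3,5-dimethoxyphenol) | COc1cc(Oc2c(OC)cc(OC)cc2O)c(Oc2cc(OC)c(OC)c(OC)c2)c(Oc2c(OC)cc(OC)cc2O)c1 | intermediate
12 | 3,5-dimethoxyphenol | COc1cc(O)cc(OC)c1 | starting material
13 | 2-bromo-3,5-dimethoxyphenol | COc1cc(O)c(Br)c(OC)c1 | intermediate
14 | (2-bromo-3,5-dimethoxyphenoxy)di-tert-butylsilyl trifluoromethanesulfonate | COc1cc(O[Si](OS(=O)(=O)C(F)(F)F)(C(C)(C)C)C(C)(C)C)c(Br)c(OC)c1 | intermediate
15 | 1,3-bis{2-[(2-bromo-3,5-dimethoxyphenoxy)di-tert-butylsilyloxy]-4,6-dimethoxyphenoxy}-5-methoxy-2-(3,4,5-trimethoxyphenoxy)benzene | COc1cc(Oc2c(OC)cc(OC)cc2O[Si](C(C)(C)C)(C(C)(C)C)Oc2cc(OC)cc(OC)c2Br)c(Oc2cc(OC)c(OC)c(OC)c2)c(Oc2c(OC)cc(OC)cc2O[Si](C(C)(C)C)(C(C)(C)C)Oc2cc(OC)cc(OC)c2Br)c1 | intermediate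
16 | 1,3-bis[(6,6-di-tert-butyl-1,3,9,11-tetramethoxydibenzo[d,f][1,3,2]dioxasilepin-4-yl)oxy]-5-methoxy-2-(3,4,5-trimethoxyphenoxy)benzene | COc1cc(Oc2c(OC)cc(OC)c3c2O[Si](C(C)(C)C)(C(C)(C)C)Oc2cc(OC)cc(OC)c2-3)c(Oc2cc(OC)c(OC)c(OC)c2)c(Oc2c(OC)cc(OC)c3c2O[Si](C(C)(C)C)(C(C)(C)C)Oc2cc(OC)cc(OC)c2-3)c1 | intermediate
17 | 3,3'-{[5-methoxy-2-(3,4,5-trimethoxyphenoxy)-1,3-phenylene]bis(oxy)}bis(4,4',6,6'-tetramethoxybiphenyl-2,2'-diol) | COc1cc(Oc2c(OC)cc(OC)c(-c3c(O)cc(OC)cc3OC)c2O)c(Oc2cc(OC)c(OC)c(OC)c2)c(Oc2c(OC)cc(OC)c(-c3c(O)cc(OC)cc3OC)c2O)c1 | intermediate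
18 | CNP0279880.0 | Oc1cc(O)c(-c2c(O)cc(O)c(Oc3cc(O)cc(Oc4c(O)cc(O)c(-c5c(O)cc(O)cc5O)c4O)c3Oc3cc(O)c(O)c(O)c3)c2O)c(O)c1 | target

Total step count: 11
Longest linear sequence: 10 (steps 1 to 6 and 8 to 11). Step 7 is the side branch.

**Steps most likely to fail**

**Step 9.**
- What may go wrong: oxidative addition into a bromide flanked by two oxygens on an electron-rich ring is slow.
- Once the arylpalladium species exists, several processes can outrun the crowded C-H cleavage between two oxygen substituents. These are reduction of the C-Pd bond, palladation of a neighbouring methoxy or tert-butyl C-H bond, and base-induced loss of the silicon bridge.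
- With two sites, stalling at either end costs material.
- The fallback replaces the tethered C-H arylation with an intermolecular cross-coupling. It sets out from 11. Twofold ortho-bromination with NBS and catalytic iPr2NH in CH2Cl2 follows the same control as in step 7, the free phenol rings B and D being the most activated rings. It should give 2,2'-{[5-methoxy-2-(3,4,5-trimethoxyphenoxy)-1,3-phenylene]bis(oxy)}bis(6-bromo-3,5-dimethoxyphenol) F1. MeI and K2CO3 in DMF then cap both hydroxyls to give 1,3-bis(3-bromo-2,4,6-trimethoxyphenoxy)-5-methoxy-2-(3,4,5-trimethoxyphenoxy)benzene F2. A twofold Suzuki-Miyaura coupling follows with 2,4,6-trimethoxyphenylboronic acid (Pd(OAc)2, SPhos, K3PO4, toluene-water, 100 °C), a ligand system known for biaryls with four ortho substituents. It gives 1,3-bis[(2,2',4,4',6,6'-hexamethoxybiphenyl-3-yl)oxy]-5-methoxy-2-(3,4,5-trimethoxyphenoxy)benzene F3. BBr3 under the conditions of step 11 cleaves all sixteen methyl ethers, and the route is rejoined at 18.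

**Step 8.**
- What may go wrong: the monotriflate may scramble to the symmetrical bis(aryloxy)silane.
- The second silylation may also stall at the crowded ring B and ring D hydroxyls, so that only one arm is attached.
- The fallback uses a smaller silicon bridge, installed from an isolable chlorosilane. It sets out from 13 and 11. Compound 13 is treated with excess iPr2SiCl2 and Et3N in CH2Cl2 at 0 °C, and the excess dichlorosilane is removed under vacuum to leave (2-bromo-3,5-dimethoxyphenoxy)chlorodiisopropylsilane F4. Reaction of this with 11 and imidazole in DMF at rt gives the bis(diisopropylsilylene)-tethered dibromide F5. The conditions of step 9 then close both rings to give the bis(6,6-diisopropyldibenzodioxasilepine) F6. Bu4NF and AcOH as in step 10 remove both bridges, and the route is rejoined at 17.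

**Step 5.**
- What may go wrong: the copper phenoxide of a hydroxyl flanked by two bulky aryloxy groups may fail to engage the iodide.
- Reductive deiodination, or oxidation of the electron-rich phenol by traces of air, would then take over.
- The fallback makes the central ether by SNAr instead of copper catalysis. It sets out from 8. 4-Fluoro-2,6-dimethoxybenzaldehyde has its fluorine para to the formyl group and meta to both methoxy groups. With Cs2CO3 in DMSO at 110 °C it should give 4-{2,6-bis[2-(benzyloxy)-4,6-dimethoxyphenoxy]-4-methoxyphenoxy}-2,6-dimethoxybenzaldehyde F7. Baeyer-Villiger oxidation with mCPBA gives the ring E formate F8. Catalytic K2CO3 in MeOH releases 4-{2,6-bis[2-(benzyloxy)-4,6-dimethoxyphenoxy]-4-methoxyphenoxy}-2,6-dimethoxyphenol F9. MeI and K2CO3 in DMF methylate this hydroxyl, and the route is rejoined at 10.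

**Further compounds**
F1 | step 9 | 2,2'-{[5-methoxy-2-(3,4,5-trimethoxyphenoxy)-1,3-phenylene]bis(oxy)}bis(6-bromo-3,5-dimethoxyphenol) | COc1cc(Oc2c(OC)cc(OC)c(Br)c2O)c(Oc2cc(OC)c(OC)c(OC)c2)c(Oc2c(OC)cc(OC)c(Br)c2O)c1
F2 | step 9 | 1,3-bis(3-bromo-2,4,6-trimethoxyphenoxy)-5-methoxy-2-(3,4,5-trimethoxyphenoxy)benzene | COc1cc(Oc2c(OC)cc(OC)c(Br)c2OC)c(Oc2cc(OC)c(OC)c(OC)c2)c(Oc2c(OC)cc(OC)c(Br)c2OC)c1
F3 | step 9 | 1,3-bis[(2,2',4,4',6,6'-hexamethoxybiphenyl-3-yl)oxy]-5-methoxy-2-(3,4,5-trimethoxyphenoxy)benzene | COc1cc(Oc2c(OC)cc(OC)c(-c3c(OC)cc(OC)cc3OC)c2OC)c(Oc2cc(OC)c(OC)c(OC)c2)c(Oc2c(OC)cc(OC)c(-c3c(OC)cc(OC)cc3OC)c2OC)c1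
F4 | step 8 | (2-bromo-3,5-dimethoxyphenoxy)chlorodiisopropylsilane | COc1cc(O[Si](Cl)(C(C)C)C(C)C)c(Br)c(OC)c1
F5 | step 8 | bis(diisopropylsilylene)-tethered dibromide (diisopropyl analogue of 15) | COc1cc(Oc2c(OC)cc(OC)cc2O[Si](C(C)C)(C(C)C)Oc2cc(OC)cc(OC)c2Br)c(Oc2cc(OC)c(OC)c(OC)c2)c(Oc2c(OC)cc(OC)cc2O[Si](C(C)C)(C(C)C)Oc2cc(OC)cc(OC)c2Br)c1
F6 | step 8 | bis(6,6-diisopropyldibenzodioxasilepine) (diisopropyl analogue of 16) | COc1cc(Oc2c(OC)cc(OC)c3c2O[Si](C(C)C)(C(C)C)Oc2cc(OC)cc(OC)c2-3)c(Oc2cc(OC)c(OC)c(OC)c2)c(Oc2c(OC)cc(OC)c3c2O[Si](C(C)C)(C(C)C)Oc2cc(OC)cc(OC)c2-3)c1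
F7 | step 5 | 4-{2,6-bis[2-(benzyloxy)-4,6-dimethoxyphenoxy]-4-methoxyphenoxy}-2,6-dimethoxybenzaldehyde | COc1cc(Oc2c(OC)cc(OC)cc2OCc2ccccc2)c(Oc2cc(OC)c(C=O)c(OC)c2)c(Oc2c(OC)cc(OC)cc2OCc2ccccc2)c1
F8 | step 5 | 4-{2,6-bis[2-(benzyloxy)-4,6-dimethoxyphenoxy]-4-methoxyphenoxy}-2,6-dimethoxyphenyl formate | COc1cc(Oc2c(OC)cc(OC)cc2OCc2ccccc2)c(Oc2cc(OC)c(OC=O)c(OC)c2)c(Oc2c(OC)cc(OC)cc2OCc2ccccc2)c1
F9 | step 5 | 4-{2,6-bis[2-(benzyloxy)-4,6-dimethoxyphenoxy]-4-methoxyphenoxy}-2,6-dimethoxyphenol | COc1cc(Oc2c(OC)cc(OC)cc2OCc2ccccc2)c(Oc2cc(OC)c(O)c(OC)c2)c(Oc2c(OC)cc(OC)cc2OCc2ccccc2)c1
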